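The earlier runs and the new flask stem from a simulated flask for substances that don't exist; noise was put on by code.

Tuesday's and Saturday's runs, at the same charge of coupling partner, are the guide to the two flasks now on the bench.

| flask | substrate | coupling partner | remark | time |
|---|---|---|---|---|
| Tuesday's | 0.25 M | 0.70 M | run made earlier |  |
| Saturday's | 0.54 M | 0.70 M | run made earlier |  |
| south-west | 0.30 M | 0.700 M |  | 20 min |
| south-east | 1.0 M | 0.700 M |  | 5.0 min |

| run | time / min | target / % | substrate / % |
|---|---|---|---|
| Tuesday's | 0.667 | 40.0 | 57.4 |
| Tuesday's | 1.33 | 45.6 | 52.0 |
| Tuesday's | 2.00 | 47.2 | 51.0 |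
| Tuesday's | 3.00 | 47.8 | 51.6 |
| Tuesday's | 4.00 | 46.7 | 49.4 |
| Saturday's | 0.333 | 30.7 | 70.5 |
| Saturday's | 0.833 | 38.1 | 61.1 |
| Saturday's | 1.50 | 39.1 | 56.1 |
| Saturday's | 2.50 | 42.9 | 56.4 |
| Saturday's | 4.00 | 41.5 | 56.1 |

(scatter of a reading: 1 percentage point)

- a reading of substrate is of its free form alone

- the winner by amount of target, in percent of the substrate charged; "neither" if no more than 2 percentage points parts them (south-west / south-east / neither)
- how much target is there at the end, in percent of the substrate charged: south-west
- how much target is there at the end, in percent of the substrate charged: south-east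

In both runs the readings of target and substrate level off by about 2.00 min, so each run is read as reaching a balance of substrate and coupling partner with target. Reading K = c(target)/(c(substrate)·c(coupling partner)), with the partner taken as charge minus target, at the last readings of the two runs gives a mean of 1.59 M⁻¹.

But at 4.00 min target and substrate fall short of the charge, by 3.9 percentage points on Tuesday's and 2.4 points on Saturday's, each gap carrying the scatter of two readings. The mean gap over the time gives 0.00787 min⁻¹, the leak: the share of the charge leaving the mass balance per minute.

Taken as equal in both new flasks, it removes 15.7% from south-west and 3.94% from south-east. K without the leak gives 47.0% of target in south-west and 35.4% in south-east. Scaled by what the leak leaves, the bench should find 39.6% in south-west and 34.0% in south-east. This reckoning of mine therefore puts south-west ahead by 5.6 points, more than the margin of 2 points. Neither flask should stand past its time, and south-west is reckoned to lose more than south-east.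

The forecast says south-west, with 46.5% (44.5% to 48.5%) and 35% (33% to 37.5%), “assuming no slow loss of target”. For south-west it stands higher than this reckoning.

South-west gives 39.8% and south-east 33.5%, so south-west wins, and the forecast's south-west figure stands 6.7 points too high.

coupling partner ⇌ dormant form (K = 0.740, k = 0.0370 s⁻¹); substrate + coupling partner ⇌ isomer of the product (K = 3.10 M⁻¹, k = 9.10 × 10⁻⁴ M⁻¹ s⁻¹); substrate + coupling partner ⇌ target (K = 2.80 M⁻¹, k = 0.0470 M⁻¹ s⁻¹) Beside the reckoned leak stands the isomer of the product: 14.4% in south-west at 20.0 min against 15.7% reckoned, and 3.63% in south-east at 5.00 min against 3.94%. The neighbour is south-east with 1.7 M of substrate. There K gives 27.3% of target, and the leak over 5.0 min brings that to 26.2%. That neighbour flask holds 25.5% of target, with 2.80% of isomer of the product.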